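**Assumption:** the target has no stereocentre and no stereogenic double bond, so it is one achiral compound and no stereocontrol is needed.

## Retrosynthetic overview

1. Phenethyl icosanoate is cut at C2–C3 of the acyl chain. One half is an octadecyl group carried as a nucleophile on boron; the other is 2-phenylethyl bromoacetate, whose α-carbon reacts as an α-acyl cation (enolonium) equivalent.
2. B-Octadecyl-9-BBN comes from 1-octadecene and 9-BBN by anti-Markovnikov hydroboration, in the same pot as the C–C bond formation.
3. 2-Phenylethyl bromoacetate comes from 2-phenylethanol and bromoacetic acid (ester C–O bond, made first).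
4. No ring is formed. The benzene ring is bought with 2-phenylethanol, and the 9-BBN bicycle is only a carrier that leaves at work-up.

## Route

Step 1
Reactants: 1 2-phenylethanol; 2 bromoacetic acid
Product: 3 2-phenylethyl bromoacetate
Conditions: 2 (1.1 equiv), TsOH·H2O (2 mol%), toluene, reflux, Dean–Stark, 4 h; aq. NaHCO3 wash
Reagents that add atoms: none
Why: Fischer esterification driven to completion by azeotropic removal of water; the primary C–Br bond is inert to the acidic conditions and no stereocentre is involved.

Step 2
Reactants: 4 1-octadecene; 5 9-BBN; 3 2-phenylethyl bromoacetate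
Product: 8 2-phenylethyl icosanoate, via B-octadecyl-9-BBN 6 (not isolated), via alpha-boryl ester 7 (not isolated)
Conditions: 4 (1.1 equiv), 5 (0.5 M in THF, 1.1 equiv), rt, 3 h; then 3 (1.0 equiv), 0 °C; then potassium 2,6-di-tert-butylphenoxide (1.05 equiv, pre-formed from 2,6-di-tert-butylphenol + KOtBu in THF) dropwise, 0 °C → rt, 1 h; aq. NH4Cl; SiO2, then recrystallisation from acetone
Reagents that add atoms: none
Why: Brown α-alkylation of an α-bromo ester with an organoborane (hydroboration followed by a boron-ate 1,2-metallate shift): boron goes to C1 of 4, the hindered phenoxide (too bulky to bind boron or attack the ester) deprotonates 3, the bromo-enolate adds to boron, the primary octadecyl group migrates from B to the α-carbon with loss of bromide, and the phenol protonates boron enolate 7 to an achiral CH2, so no stereocentre remains.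

## Compound list

1 | 2-phenylethanol | OCCc1ccccc1 | starting material
2 | bromoacetic acid | OC(=O)CBr | starting material
3 | 2-phenylethyl bromoacetate | BrCC(=O)OCCc1ccccc1 | intermediate
4 | 1-octadecene | CCCCCCCCCCCCCCCCC=C | starting material
5 | 9-borabicyclo[3.3.1]nonane (9-BBN; bridgeheads fixed cis by the bicycle) | B1C2CCCC1CCC2 | starting material
6 | 9-octadecyl-9-borabicyclo[3.3.1]nonane (B-octadecyl-9-BBN) | CCCCCCCCCCCCCCCCCCB1C2CCCC1CCC2 | intermediate
7 | 2-phenylethyl 2-(9-borabicyclo[3.3.1]nonan-9-yl)icosanoate (alpha-boryl ester, racemic at C2, in equilibrium with its O-boron enolate) | CCCCCCCCCCCCCCCCCCC(B1C2CCCC1CCC2)C(=O)OCCc1ccccc1 | intermediate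
8 | 2-phenylethyl icosanoate (phenethyl icosanoate) | CCCCCCCCCCCCCCCCCCCC(=O)OCCc1ccccc1 | target

## Step count

Total steps: 2.
Longest linear sequence: 2 (1 → 3 → 8); the hydroboration of 4 with 5 takes place inside step 2.

## Steps most likely to fail

The route has only two steps, so both are ranked. Step 2 carries nearly all the risk and is entered twice, once for each of its two separate failure modes.

**1. Step 2, the B→C migration.** The bromo-enolate of 3 may condense with itself (Darzens/Claisen) faster than it is captured by boron, or a ring B–C bond of the 9-BBN unit may migrate instead of the octadecyl group. The fallback moves the bond formation to C3–C4 and uses an ester homoenolate. It sets out from 1 and comes back at 8. Compound 1 is esterified with 3-iodopropanoic acid (TsOH cat., toluene, Dean–Stark) to 2-phenylethyl 3-iodopropanoate F1. Activated zinc dust (1,2-dibromoethane/TMSCl, THF, 35 °C) inserts into the C–I bond to give the zinc homoenolate [3-oxo-3-(2-phenylethoxy)propyl]zinc iodide F2, which is not isolated. F2 is cross-coupled with purchased 1-bromoheptadecane (CCCCCCCCCCCCCCCCCBr) under Negishi conditions for unactivated primary alkyl bromides (Pd2(dba)3 2 mol%, tricyclopentylphosphine 8 mol%, N-methylimidazole 1.2 equiv, THF/NMP, 80 °C) to give 8.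

**2. Step 2, survival and isolation of the 2-phenylethyl ester.** The base could cause loss of styrene from the PhCH2CH2–O unit or ester exchange, and 8 has to be separated from 2,6-di-tert-butylphenol. The fallback makes the C–C bond on a simple ester and brings in the phenethyl group last. It sets out from 6 (made from 4 and 5 as in step 2) and comes back at 8. Compound 6 is treated with ethyl bromoacetate and potassium 2,6-di-tert-butylphenoxide (THF, 0 °C). This passes through ethyl 2-(9-borabicyclo[3.3.1]nonan-9-yl)icosanoate F3, not isolated, and gives ethyl icosanoate F4, which is easily purified by distillation or crystallisation. F4 is then transesterified with 1 (1.5 equiv, Ti(OiPr)4 5 mol%, toluene, reflux, ethanol distilled out) to give 8.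

**3. Step 1, the esterification.** This is low risk, but the equilibrium may stall, or some bromide may be lost on prolonged heating. The fallback replaces the acid-catalysed equilibrium by irreversible acylation. It sets out from 1 and comes back at 3. Compound 1 is treated with bromoacetyl bromide (1.1 equiv) over solid NaHCO3 in CH2Cl2 at 0 °C → rt to give 3 directly. This fallback makes no new compound (F0).

## Further compounds

F1 | step 2 | 2-phenylethyl 3-iodopropanoate | O=C(CCI)OCCc1ccccc1
F2 | step 2 | [3-oxo-3-(2-phenylethoxy)propyl]zinc iodide | O=C(CC[Zn]I)OCCc1ccccc1
F3 | step 2 | ethyl 2-(9-borabicyclo[3.3.1]nonan-9-yl)icosanoate | CCCCCCCCCCCCCCCCCCC(B1C2CCCC1CCC2)C(=O)OCC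
F4 | step 2 | ethyl icosanoate | CCCCCCCCCCCCCCCCCCCC(=O)OCC
F0 | step 1 | none | none
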